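**Retrosynthetic overview**

1. Endgame: the C2 acrolein unit comes from an isopropenyl group (SeO2, then MnO2), and this from a C2 CMe2OH group. The C3 isovalerate and the side-chain (R)-2-methylbutanoate are made by acylation, and the (R)-carbinol by Noyori hydrogenation of a C5 acetyl group.
2. Key disconnection: the benzene ring of the dihydrobenzofuran is cut at C3a–C4 and C5–C6 into the dihydrofuran-fused 2-pyranone 7 and but-3-yn-2-one 8 (Diels–Alder, then loss of CO2). The strategy rests on this feature: the only carbon substituent of the benzene ring sits on C5, para to the C7a–O1 bond, while C4, C6 and C7 carry hydrogen, which is the pattern a 4-alkoxy-2-pyranone leaves with a terminal ynone.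
3. Pyranone 7 comes from 4-hydroxy-2H-pyran-2-one 4 and the (S)-epoxy aldehyde 3 (Sharpless epoxidation of prenol) by aldol addition and 5-exo epoxide opening, which builds the dihydrofuran ring with C2 and C3 trans.
4. Ring order: pyranone ring (purchased), then dihydrofuran ring (step 3), then benzene ring (step 5, the lactone bridge leaving as CO2).

Key step: step 5

Remark: the target is read as (2R,3S) (trans at C2/C3), R at the side-chain carbinol and R in the 2-methylbutanoate; 4-hydroxy-2H-pyran-2-one is taken as a catalogue compound.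

**Route**

Step 1
Reactants: 1 3-methylbut-2-en-1-ol (prenol)
Product: 2 (R)-(3,3-dimethyloxiran-2-yl)methanol
Conditions: Ti(OiPr)4 (5 mol%), D-(−)-diisopropyl tartrate (7 mol%), t-BuOOH (anhydrous, in decane), 4 Å MS, CH2Cl2, −20 °C
Reagents that add atoms: tert-butyl hydroperoxide, CC(C)(C)OO
Why: Katsuki–Sharpless asymmetric epoxidation of a trisubstituted allylic alcohol, in which the titanium/D-(−)-tartrate complex delivers the peroxide oxygen to the alkene face that gives the 2R epoxy alcohol (the L-(+)-ester gives the 2S series for this priority pattern), so the single stereocentre is set by the catalyst.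

Step 2
Reactants: 2 (R)-(3,3-dimethyloxiran-2-yl)methanol
Product: 3 (S)-3,3-dimethyloxirane-2-carbaldehyde
Conditions: SO3·pyridine, DMSO, i-Pr2NEt, CH2Cl2, 0 °C; kept as a cold solution
Reagents that add atoms: none
Why: Parikh–Doering oxidation (activated DMSO) runs under basic, non-aqueous conditions that leave the acid-labile epoxide and its stereocentre untouched, the descriptor changing from R to S only because CHO outranks the CMe2 carbon.

Step 3
Reactants: 3 (S)-3,3-dimethyloxirane-2-carbaldehyde; 4 4-hydroxy-2H-pyran-2-one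
Product: 6 (2S,3S)-3-hydroxy-2-(2-hydroxypropan-2-yl)-2,3-dihydro-4H-furo[3,2-c]pyran-4-one (trans), via syn-aldol adduct 5 (not isolated)
Conditions: K2CO3 (0.3 equiv), MeCN/H2O (10:1), 0 °C → rt; 4 added slowly to 3 (1.3 equiv)
Reagents that add atoms: none
Why: Interrupted Feist–Bénary reaction with an α,β-epoxy aldehyde as electrophile: the C3 enolate of 4 adds reversibly to the aldehyde and the C4 enolate oxygen then opens the epoxide 5-exo-tet at its CH carbon with inversion, so C2 is fixed by the Sharpless epoxide, while the trans C3 carbinol should come from the faster closure of the syn aldolate 5, which puts C3–OH and the C2 side chain on opposite faces of the new ring.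

Step 4
Reactants: 6 (2S,3S)-3-hydroxy-2-(2-hydroxypropan-2-yl)-2,3-dihydro-4H-furo[3,2-c]pyran-4-one
Product: 7 (2S,3S)-3-(triethylsilyloxy)-2-[2-(triethylsilyloxy)propan-2-yl]-2,3-dihydro-4H-furo[3,2-c]pyran-4-one
Conditions: Et3SiOTf (2.6 equiv), 2,6-lutidine (4 equiv), CH2Cl2, −78 → 0 °C; Et3N-deactivated silica
Reagents that add atoms: triethylsilyl trifluoromethanesulfonate, CC[Si](CC)(CC)OS(=O)(=O)C(F)(F)F
Why: Silylation with a silyl triflate is fast enough to cap the tertiary as well as the secondary hydroxyl at low temperature, and the lutidine buffer prevents acid-induced ionisation of the C3–O bond, so no stereocentre is touched.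

Step 5
Reactants: 7 (2S,3S)-3-(triethylsilyloxy)-2-[2-(triethylsilyloxy)propan-2-yl]-2,3-dihydro-4H-furo[3,2-c]pyran-4-one; 8 but-3-yn-2-one
Product: 10 1-[(2S,3S)-3-(triethylsilyloxy)-2-[2-(triethylsilyloxy)propan-2-yl]-2,3-dihydrobenzofuran-5-yl]ethan-1-one, via bridged lactone cycloadduct 9 (not isolated)
Conditions: 8 (6 equiv, in portions), BHT (cat.), toluene, sealed tube, 150 °C
Reagents that add atoms: none
Why: The pyranone diene (C3a=C7a–C7=C6, furopyranone numbering) adds the ynone in a thermal [4+2] cycloaddition to give the 2-oxabicyclo[2.2.2]octadienone 9, which expels CO2 by retro-[4+2] at the same temperature and leaves the benzene ring. The closest known reaction type is the Diels–Alder/retro-Diels–Alder benzannulation of 4-alkoxy-2-pyranones with acetylenic esters and ketones. The six-membered carbocycle is closed by intermolecular cycloaddition, forming C3a–C4 and C5–C6 (benzofuran numbering), and becomes aromatic on loss of the lactone bridge. No stereocentre is created; C2 and C3 are spectators, and their trans arrangement leaves no hydrogen anti to the C3 silyloxy group for silanol loss. The selectivity needed is regiochemical: the ring oxygen O1 on C7a makes C3a the nucleophilic diene terminus, which bonds to the unsubstituted β-carbon of the ynone, and the unhindered C6 takes the acetyl-bearing carbon, so sterics and electronics both place the acetyl group para to O1.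

Step 6
Reactants: 10 1-[(2S,3S)-3-(triethylsilyloxy)-2-[2-(triethylsilyloxy)propan-2-yl]-2,3-dihydrobenzofuran-5-yl]ethan-1-one
Product: 11 (1R)-1-[(2S,3S)-3-(triethylsilyloxy)-2-[2-(triethylsilyloxy)propan-2-yl]-2,3-dihydrobenzofuran-5-yl]ethan-1-ol
Conditions: RuCl2[(S)-xylbinap][(S)-daipen] (0.5 mol%), t-BuOK (2 mol%), H2 (8 atm), i-PrOH, 25 °C
Reagents that add atoms: none
Why: Noyori asymmetric hydrogenation of an aryl methyl ketone by the bifunctional BINAP/diamine ruthenium hydride, in which the (S)-XylBINAP/(S)-DAIPEN pair should add hydrogen to the ketone face that gives the (R)-1-arylethanol independently of the remote ring stereocentres, the weakly basic medium sparing both silyl ethers.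

Step 7
Reactants: 11 (1R)-1-[(2S,3S)-3-(triethylsilyloxy)-2-[2-(triethylsilyloxy)propan-2-yl]-2,3-dihydrobenzofuran-5-yl]ethan-1-ol; 12 (R)-2-methylbutanoic acid
Product: 13 (1R)-1-[(2S,3S)-3-(triethylsilyloxy)-2-[2-(triethylsilyloxy)propan-2-yl]-2,3-dihydrobenzofuran-5-yl]ethyl (2R)-2-methylbutanoate
Conditions: N,N'-diisopropylcarbodiimide, DMAP (cat.), CH2Cl2, 0 °C → rt
Reagents that add atoms: none
Why: Steglich esterification (carbodiimide activation, DMAP acyl transfer) does not break the carbinol C–O bond, so its R configuration is retained, and the α-stereocentre of the simple α-alkyl acid should not epimerise at 0 °C.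

Step 8
Reactants: 13 (1R)-1-[(2S,3S)-3-(triethylsilyloxy)-2-[2-(triethylsilyloxy)propan-2-yl]-2,3-dihydrobenzofuran-5-yl]ethyl (2R)-2-methylbutanoate
Product: 14 (1R)-1-[(2S,3S)-3-hydroxy-2-(2-hydroxypropan-2-yl)-2,3-dihydrobenzofuran-5-yl]ethyl (2R)-2-methylbutanoate
Conditions: TBAF, AcOH (1:1, 2.5 equiv each), THF, 0 °C → rt
Reagents that add atoms: none
Why: Fluoride-induced cleavage of both triethylsilyl ethers (strong Si–F bond), with acetic acid buffering so that the benzylic ester is neither cleaved nor shifted and no stereocentre is touched.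

Step 9
Reactants: 14 (1R)-1-[(2S,3S)-3-hydroxy-2-(2-hydroxypropan-2-yl)-2,3-dihydrobenzofuran-5-yl]ethyl (2R)-2-methylbutanoate; 15 3-methylbutanoic anhydride (isovaleric anhydride)
Product: 16 (2S,3S)-2-(2-hydroxypropan-2-yl)-5-[(1R)-1-{[(2R)-2-methylbutanoyl]oxy}ethyl]-2,3-dihydrobenzofuran-3-yl 3-methylbutanoate
Conditions: 15 (1.2 equiv), DMAP (cat.), pyridine/CH2Cl2, 0 °C
Reagents that add atoms: none
Why: DMAP-catalysed acylation with an anhydride discriminates the secondary C3 hydroxyl from the tertiary one on steric grounds and leaves the C3–O bond intact, so the 3S configuration stays.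

Step 10
Reactants: 16 (2S,3S)-2-(2-hydroxypropan-2-yl)-5-[(1R)-1-{[(2R)-2-methylbutanoyl]oxy}ethyl]-2,3-dihydrobenzofuran-3-yl 3-methylbutanoate
Product: 17 (2R,3S)-5-[(1R)-1-{[(2R)-2-methylbutanoyl]oxy}ethyl]-2-(prop-1-en-2-yl)-2,3-dihydrobenzofuran-3-yl 3-methylbutanoate
Conditions: SOCl2, pyridine, CH2Cl2, −10 → 0 °C
Reagents that add atoms: none
Why: Dehydration of the tertiary alcohol through its chlorosulfite with pyridine as base (E2-like) should take a proton from one of the two methyl groups rather than the hindered, oxygen-flanked C2–H and so give the isopropenyl group, the buffered medium sparing both benzylic esters and the C2 descriptor changing to R only through the change of substituent priority.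

Step 11
Reactants: 17 (2R,3S)-5-[(1R)-1-{[(2R)-2-methylbutanoyl]oxy}ethyl]-2-(prop-1-en-2-yl)-2,3-dihydrobenzofuran-3-yl 3-methylbutanoate
Product: 18 (2R,3S)-2-(3-hydroxyprop-1-en-2-yl)-5-[(1R)-1-{[(2R)-2-methylbutanoyl]oxy}ethyl]-2,3-dihydrobenzofuran-3-yl 3-methylbutanoate
Conditions: SeO2 (30 mol%), t-BuOOH (3 equiv, in decane), CH2Cl2, 0 °C → rt
Reagents that add atoms: tert-butyl hydroperoxide, CC(C)(C)OO (terminal oxygen source); selenium dioxide, O=[Se]=O (catalytic oxygen carrier)
Why: Selenium dioxide allylic oxidation in its catalytic hydroperoxide form: ene reaction at the terminal CH2 with hydrogen taken from the methyl group (preferred over the methine C2–H of a 1,1-disubstituted alkene), then [2,3]-sigmatropic shift of the allylic seleninic acid, returns the double bond to its place and leaves CH2OH under near-neutral conditions that should spare the esters and all stereocentres.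

Step 12
Reactants: 18 (2R,3S)-2-(3-hydroxyprop-1-en-2-yl)-5-[(1R)-1-{[(2R)-2-methylbutanoyl]oxy}ethyl]-2,3-dihydrobenzofuran-3-yl 3-methylbutanoate
Product: 19 (2R,3S)-5-[(1R)-1-{[(2R)-2-methylbutanoyl]oxy}ethyl]-2-(3-oxoprop-1-en-2-yl)-2,3-dihydrobenzofuran-3-yl 3-methylbutanoate (CNP0154159.1)
Conditions: MnO2 (activated, excess), CH2Cl2, rt
Reagents that add atoms: none
Why: Manganese dioxide oxidation is selective for the primary allylic alcohol and gives the α-substituted acrolein on the solid surface under neutral conditions, with no ester or stereocentre affected.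

**Compound list**

1 | 3-methylbut-2-en-1-ol | CC(C)=CCO | starting material
2 | (R)-(3,3-dimethyloxiran-2-yl)methanol | CC1(C)O[C@@H]1CO | intermediate
3 | (S)-3,3-dimethyloxirane-2-carbaldehyde | CC1(C)O[C@@H]1C=O | intermediate
4 | 4-hydroxy-2H-pyran-2-one | O=C1C=C(O)C=CO1 | starting material
5 | 3-[(S)-[(2R)-3,3-dimethyloxiran-2-yl](hydroxy)methyl]-4-hydroxy-2H-pyran-2-one (syn-aldol adduct, not isolated) | O=C1OC=CC(O)=C1[C@H](O)[C@H]1OC1(C)C | intermediate
6 | (2S,3S)-3-hydroxy-2-(2-hydroxypropan-2-yl)-2,3-dihydro-4H-furo[3,2-c]pyran-4-one | CC(C)(O)[C@H]1OC2=C(C(=O)OC=C2)[C@@H]1O | intermediate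
7 | (2S,3S)-3-(triethylsilyloxy)-2-[2-(triethylsilyloxy)propan-2-yl]-2,3-dihydro-4H-furo[3,2-c]pyran-4-one | CC(C)(O[Si](CC)(CC)CC)[C@H]1OC2=C(C(=O)OC=C2)[C@@H]1O[Si](CC)(CC)CC | intermediate
8 | but-3-yn-2-one | CC(=O)C#C | starting material
9 | bridged lactone cycloadduct of 7 and 8 (2-oxabicyclo[2.2.2]octa-5,7-dien-3-one core; new bonds from pyranone C3a to the alkyne CH and from C6 to the acetyl-bearing carbon; either face, not isolated) | CC(C)(O[Si](CC)(CC)CC)[C@H]1OC2=CC3OC(=O)C2(C=C3C(C)=O)[C@@H]1O[Si](CC)(CC)CC | intermediate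
10 | 1-[(2S,3S)-3-(triethylsilyloxy)-2-[2-(triethylsilyloxy)propan-2-yl]-2,3-dihydrobenzofuran-5-yl]ethan-1-one | CC(C)(O[Si](CC)(CC)CC)[C@H]1Oc2ccc(C(C)=O)cc2[C@@H]1O[Si](CC)(CC)CC | intermediate
11 | (1R)-1-[(2S,3S)-3-(triethylsilyloxy)-2-[2-(triethylsilyloxy)propan-2-yl]-2,3-dihydrobenzofuran-5-yl]ethan-1-ol | CC(C)(O[Si](CC)(CC)CC)[C@H]1Oc2ccc([C@@H](C)O)cc2[C@@H]1O[Si](CC)(CC)CC | intermediate
12 | (R)-2-methylbutanoic acid | CC[C@@H](C)C(=O)O | starting material
13 | (1R)-1-[(2S,3S)-3-(triethylsilyloxy)-2-[2-(triethylsilyloxy)propan-2-yl]-2,3-dihydrobenzofuran-5-yl]ethyl (2R)-2-methylbutanoate | CC(C)(O[Si](CC)(CC)CC)[C@H]1Oc2ccc([C@@H](C)OC(=O)[C@H](C)CC)cc2[C@@H]1O[Si](CC)(CC)CC | intermediate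
14 | (1R)-1-[(2S,3S)-3-hydroxy-2-(2-hydroxypropan-2-yl)-2,3-dihydrobenzofuran-5-yl]ethyl (2R)-2-methylbutanoate | CC(C)(O)[C@H]1Oc2ccc([C@@H](C)OC(=O)[C@H](C)CC)cc2[C@@H]1O | intermediate
15 | 3-methylbutanoic anhydride | CC(C)CC(=O)OC(=O)CC(C)C | starting material
16 | (2S,3S)-2-(2-hydroxypropan-2-yl)-5-[(1R)-1-{[(2R)-2-methylbutanoyl]oxy}ethyl]-2,3-dihydrobenzofuran-3-yl 3-methylbutanoate | CC(C)(O)[C@H]1Oc2ccc([C@@H](C)OC(=O)[C@H](C)CC)cc2[C@@H]1OC(=O)CC(C)C | intermediate
17 | (2R,3S)-5-[(1R)-1-{[(2R)-2-methylbutanoyl]oxy}ethyl]-2-(prop-1-en-2-yl)-2,3-dihydrobenzofuran-3-yl 3-methylbutanoate | C=C(C)[C@H]1Oc2ccc([C@@H](C)OC(=O)[C@H](C)CC)cc2[C@@H]1OC(=O)CC(C)C | intermediate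
18 | (2R,3S)-2-(3-hydroxyprop-1-en-2-yl)-5-[(1R)-1-{[(2R)-2-methylbutanoyl]oxy}ethyl]-2,3-dihydrobenzofuran-3-yl 3-methylbutanoate | C=C(CO)[C@H]1Oc2ccc([C@@H](C)OC(=O)[C@H](C)CC)cc2[C@@H]1OC(=O)CC(C)C | intermediate
19 | (2R,3S)-5-[(1R)-1-{[(2R)-2-methylbutanoyl]oxy}ethyl]-2-(3-oxoprop-1-en-2-yl)-2,3-dihydrobenzofuran-3-yl 3-methylbutanoate | C=C(C=O)[C@H]1Oc2ccc([C@@H](C)OC(=O)[C@H](C)CC)cc2[C@@H]1OC(=O)CC(C)C | target

**Step count and risks**

Total steps: 12. Longest linear sequence: 12 steps (prenol 1 to target 19).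

The three steps most likely to fail:

Step 5 (key step). The ynone may oligomerise at the temperature the pyranone needs before it is captured, and long heating may let the diene lose triethylsilanol to the aromatic furan; leakage to the C4-acetyl regioisomer is the smaller concern. The fallback keeps the disconnection but brings in the acetyl group through an ester. It sets out from 7, which is heated with methyl propiolate (thermally more robust, usable in large excess, same steric and electronic bias) in toluene at 150 °C. This should give, by way of the propiolate cycloadduct F1 and loss of CO2, the methyl 5-carboxylate F2. MeNH(OMe)·HCl with i-PrMgCl (THF, −20 °C) turns F2 into the Weinreb amide F3, and MeMgBr (THF, 0 °C) gives ketone 10, where the route is rejoined.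

Step 3. The aldol step may not equilibrate fast enough, so that ring closure runs through the anti aldolate and gives the cis-3-ol (poor cis/trans control); dehydration of the aldol to the alkylidene dione and its capture by a second pyranone is the side channel that the slow addition is meant to suppress. The fallback keeps the cis material, which has the correct C2, and sets C3 by an invertive esterification instead of by the ring closure. It sets out from 3 and 4, whose cis closure product is the cis-diol F4. F4 is taken through the chemistry of steps 4 to 8 with the same reagents, giving in turn the cis bis-silyl ether F5, by way of the cis cycloadduct F6 the cis acetyl dihydrobenzofuran F7, the cis (R)-alcohol F8, the cis 2-methylbutanoate F9 and the cis diol ester F10. Mitsunobu reaction of F10 with 3-methylbutanoic acid (PPh3, DIAD, THF, 0 °C) acylates the secondary benzylic hydroxyl with inversion at C3 and gives 16, where the route is rejoined. Elimination to the benzofuran is the side reaction to watch in the cis series, since C2–H is anti to the leaving group.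

Step 11. The ene reaction may take the C2 methine hydrogen instead of a methyl hydrogen, or acidic selenium species may ionise the two benzylic esters and over-oxidise the product. The fallback replaces the selenium chemistry by halogenation and oxygen transfer. It sets out from 17: ene-type chlorination with NaOCl/CeCl3·7H2O (CH2Cl2/H2O, 0 °C) should give the allylic chloride F11, and oxidation of F11 with N-methylmorpholine N-oxide (MeCN, rt; Kornblum-type oxidation of an activated halide) gives aldehyde 19 directly, so that 18 and step 12 are bypassed.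

**Further compounds**

F1 | step 5 | bridged lactone cycloadduct of 7 and methyl propiolate (methyl ester in place of the acetyl group of 9; not isolated) | CC(C)(O[Si](CC)(CC)CC)[C@H]1OC2=CC3OC(=O)C2(C=C3C(=O)OC)[C@@H]1O[Si](CC)(CC)CC
F2 | step 5 | methyl (2S,3S)-3-(triethylsilyloxy)-2-[2-(triethylsilyloxy)propan-2-yl]-2,3-dihydrobenzofuran-5-carboxylate | CC(C)(O[Si](CC)(CC)CC)[C@H]1Oc2ccc(C(=O)OC)cc2[C@@H]1O[Si](CC)(CC)CC
F3 | step 5 | (2S,3S)-N-methoxy-N-methyl-3-(triethylsilyloxy)-2-[2-(triethylsilyloxy)propan-2-yl]-2,3-dihydrobenzofuran-5-carboxamide | CC(C)(O[Si](CC)(CC)CC)[C@H]1Oc2ccc(C(=O)N(C)OC)cc2[C@@H]1O[Si](CC)(CC)CC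
F4 | step 3 | (2S,3R)-3-hydroxy-2-(2-hydroxypropan-2-yl)-2,3-dihydro-4H-furo[3,2-c]pyran-4-one (cis-diol) | CC(C)(O)[C@H]1OC2=C(C(=O)OC=C2)[C@H]1O
F5 | step 3 | (2S,3R)-3-(triethylsilyloxy)-2-[2-(triethylsilyloxy)propan-2-yl]-2,3-dihydro-4H-furo[3,2-c]pyran-4-one | CC(C)(O[Si](CC)(CC)CC)[C@H]1OC2=C(C(=O)OC=C2)[C@H]1O[Si](CC)(CC)CC
F6 | step 3 | bridged lactone cycloadduct of F5 and 8 (cis series; not isolated) | CC(C)(O[Si](CC)(CC)CC)[C@H]1OC2=CC3OC(=O)C2(C=C3C(C)=O)[C@H]1O[Si](CC)(CC)CC
F7 | step 3 | 1-[(2S,3R)-3-(triethylsilyloxy)-2-[2-(triethylsilyloxy)propan-2-yl]-2,3-dihydrobenzofuran-5-yl]ethan-1-one | CC(C)(O[Si](CC)(CC)CC)[C@H]1Oc2ccc(C(C)=O)cc2[C@H]1O[Si](CC)(CC)CC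
F8 | step 3 | (1R)-1-[(2S,3R)-3-(triethylsilyloxy)-2-[2-(triethylsilyloxy)propan-2-yl]-2,3-dihydrobenzofuran-5-yl]ethan-1-ol | CC(C)(O[Si](CC)(CC)CC)[C@H]1Oc2ccc([C@@H](C)O)cc2[C@H]1O[Si](CC)(CC)CC
F9 | step 3 | (1R)-1-[(2S,3R)-3-(triethylsilyloxy)-2-[2-(triethylsilyloxy)propan-2-yl]-2,3-dihydrobenzofuran-5-yl]ethyl (2R)-2-methylbutanoate | CC(C)(O[Si](CC)(CC)CC)[C@H]1Oc2ccc([C@@H](C)OC(=O)[C@H](C)CC)cc2[C@H]1O[Si](CC)(CC)CC
F10 | step 3 | (1R)-1-[(2S,3R)-3-hydroxy-2-(2-hydroxypropan-2-yl)-2,3-dihydrobenzofuran-5-yl]ethyl (2R)-2-methylbutanoate | CC(C)(O)[C@H]1Oc2ccc([C@@H](C)OC(=O)[C@H](C)CC)cc2[C@H]1O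
F11 | step 11 | (2R,3S)-2-(3-chloroprop-1-en-2-yl)-5-[(1R)-1-{[(2R)-2-methylbutanoyl]oxy}ethyl]-2,3-dihydrobenzofuran-3-yl 3-methylbutanoate | C=C(CCl)[C@H]1Oc2ccc([C@@H](C)OC(=O)[C@H](C)CC)cc2[C@@H]1OC(=O)CC(C)C
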